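**Plan**
Retrosynthesis: the C5 phenol is masked as a benzyl ether and an oxygen bridge is put back between C1' and C4'. The naphthalene (primed atoms, C1' on chroman C4) is then cut at C1'–C8a' and C4'–C4a', next the bond from C4 to the resulting furan, and last C2–C3 and O1–C2 of the pyran ring.
Enabling feature: the ring C1'–C2'–C3'–C4'–C4a'–C8a' holds its two substituents para (chroman C4 on C1', OMe on C4'), like the α-carbons of a 2,5-disubstituted furan. The other ring holds its OMe on C5', peri to C4' and ortho to the fusion carbon C4a', exactly as 3-methoxybenzyne does.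
Forward: the purchased benzene ring gains the pyranone ring (Claisen condensation, cyclodehydration). The derived chromanol is joined at C4 to commercial 2-methoxyfuran, the aryne cycloaddition closes the substituted naphthalene carbocycle, and removal of the bridge oxygen aromatises it.
Stereochemistry: C2 (R) comes from a ligand-controlled CuH conjugate reduction of the 2-methylchromone. C4 comes from substrate control, the furan adding to the chroman-4-ylium ion trans to the C2 methyl group; the two bridgehead centres of the cycloadduct are transient.
Key step: step 6

Assumption: the (S)-antipode of the ligand in step 3 is taken, by analogy with cyclic β-methyl enones, to deliver hydride to the face of C2 that gives (R)-6. If the sense is reversed, the equally available (R)-ligand is used and nothing else changes.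

Step 1
Reactants: 1 2',6'-dihydroxyacetophenone
Product: 2 1-[2-(benzyloxy)-6-hydroxyphenyl]ethan-1-one
Conditions: BnBr (1.0 equiv), K2CO3, acetone, reflux
Reagents that add atoms: benzyl bromide, BrCc1ccccc1
Why: Williamson ether synthesis, in which the second phenol stays tied to the ketone by an intramolecular hydrogen bond after the first alkylation and is far less nucleophilic, so one equivalent of benzyl bromide should stop at the mono-ether.

Step 2
Reactants: 2 1-[2-(benzyloxy)-6-hydroxyphenyl]ethan-1-one; 3 ethyl acetate
Product: 5 5-(benzyloxy)-2-methyl-4H-chromen-4-one, via aryl butane-1,3-dione 4 (not isolated)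
Conditions: NaH (3 equiv), EtOAc (excess), THF, reflux; aq. HCl quench; crude 4, p-TsOH·H2O (cat.), toluene, 80 °C
Reagents that add atoms: none
Why: Crossed Claisen condensation of the methyl ketone enolate with ethyl acetate (C2–C3 bond), then acid-catalysed cyclodehydration of the o-hydroxyaryl 1,3-diketone (O1–C2 bond), is the classical entry to 2-methylchromones, and a catalytic sulfonic acid is chosen because hot mineral acid would cleave the benzyl ether peri to the carbonyl group.

Step 3
Reactants: 5 5-(benzyloxy)-2-methyl-4H-chromen-4-one
Product: 6 (R)-5-(benzyloxy)-2-methylchroman-4-one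
Conditions: Cu(OAc)2·H2O (3 mol %), (S)-DTBM-SEGPHOS (3.3 mol %), (EtO)2MeSiH, t-BuOH, toluene, 0 °C → rt
Reagents that add atoms: none
Why: Asymmetric conjugate reduction with bisphosphine-ligated CuH, established for 2-alkylchromones, lets hydride reach only one face of the C2=C3 bond and so sets C2 as R, while t-BuOH protonates the copper enolate so that no base builds up that could open the ring by a retro-oxa-Michael reaction, and any over-reduction to the chromanol is harmless because that is the next intermediate.

Step 4
Reactants: 6 (R)-5-(benzyloxy)-2-methylchroman-4-one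
Product: 7 (2R,4S)-5-(benzyloxy)-2-methylchroman-4-ol (cis)
Conditions: NaBH4, MeOH, 0 °C
Reagents that add atoms: none
Why: Borohydride reduction of an aryl ketone, in which pseudoaxial hydride approach should give mainly the cis (4S) alcohol, although the C4 configuration is of no consequence because this centre is planarised in step 5, and the low temperature protects the base-sensitive C2 centre.

Step 5
Reactants: 7 (2R,4S)-5-(benzyloxy)-2-methylchroman-4-ol; 8 2-methoxyfuran
Product: 9 (2R,4R)-5-(benzyloxy)-4-(5-methoxyfuran-2-yl)-2-methylchroman (trans)
Conditions: 8 (3 equiv), (PhO)2P(O)OH (10 mol %), 4 Å MS, CH2Cl2, −20 °C → rt; Et3N quench; Et3N-deactivated silica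
Reagents that add atoms: none
Why: SN1-type Friedel–Crafts alkylation in which the mild phosphoric acid, of a kind known to tolerate 2-methoxyfuran and its 5-alkylated products, ionises the doubly ortho-oxygenated benzylic alcohol, the furan captures the cation through its free α-carbon and rearomatises by proton loss, and C4 is set trans to the equatorial C2 methyl group by pseudoaxial attack on the sofa-shaped cation, the isomer also favoured thermodynamically because the peri benzyloxy group forces the C4 substituent pseudoaxial.

Step 6
Reactants: 9 (2R,4R)-5-(benzyloxy)-4-(5-methoxyfuran-2-yl)-2-methylchroman; 10 3-methoxy-2-(trimethylsilyl)phenyl trifluoromethanesulfonate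
Product: 12 (1R,4R)-1-[(2R,4R)-5-(benzyloxy)-2-methylchroman-4-yl]-4,5-dimethoxy-1,4-dihydro-1,4-epoxynaphthalene (its 1S,4S bridgehead diastereomer forms alongside and is carried on unseparated), via 3-methoxybenzyne 11 (not isolated)
Conditions: 10 (1.5 equiv), CsF (3 equiv), MeCN, rt; filtration through basic alumina
Reagents that add atoms: none
Why: Fluoride attacks the silicon of 10 and triflate departs, giving 3-methoxybenzyne 11, which the electron-rich furan of 9 traps in a concerted but asynchronous [4+2] cycloaddition, the aryne–furan Diels–Alder reaction that is well known for 3-alkoxybenzynes and 2-alkoxyfurans. The one ring closed, the six-membered carbocycle C1'–C2'–C3'–C4'–C4a'–C8a', arises by intermolecular suprafacial addition of the aryne bond C4a'–C8a' across the two furan α-carbons, so that C1'–C8a' and C4'–C4a' form in one event and the furan oxygen remains as the 1,4-bridge. The selectivity needed is head-to-head regiochemistry: the inductively withdrawing methoxy group distorts the aryne so that the carbon meta to it is the electrophilic terminus, while the furan methoxy group places the largest HOMO coefficient on the remote, chromanyl-bearing α-carbon, so the leading bond is C1'–C8a' and the two methoxy groups end up peri, an outcome that sterics reinforce by keeping the bulky chromanyl group away from the aryne methoxy group. The new bridgehead stereocentres C1' and C4' are fixed relative to each other by the oxygen bridge, and their sense relative to C4 depends only on which furan face is attacked, for which the C4 centre should exert little bias; this is immaterial because both centres vanish in step 7. The medium is aprotic and neutral to weakly basic, so the acid-labile methoxyfuran, the bridged ketal, the benzyl ether and the C2 and C4 centres should all persist.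

Step 7
Reactants: 12 (1R,4R)-1-[(2R,4R)-5-(benzyloxy)-2-methylchroman-4-yl]-4,5-dimethoxy-1,4-dihydro-1,4-epoxynaphthalene (both bridgehead diastereomers)
Product: 13 (2R,4S)-5-(benzyloxy)-4-(4,5-dimethoxynaphthalen-1-yl)-2-methylchroman
Conditions: TiCl4 (4 equiv), Zn dust (8 equiv), THF, reflux 1 h; cool to 0 °C, add 12 in THF, 0 °C → rt
Reagents that add atoms: none
Why: Deoxygenative aromatisation of a 1,4-epoxy-1,4-dihydronaphthalene with pre-formed divalent titanium, in which the oxophilic metal opens the bridge at the ketal carbon C4' (the exocyclic methoxy group cannot leave because a bridgehead oxocarbenium ion is geometrically impossible) and two-electron transfer then expels the titanium-bound oxygen from C1', so both substituents stay, both diastereomers converge and no cation forms on the carbon next to the C4 stereocentre.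

Step 8
Reactants: 13 (2R,4S)-5-(benzyloxy)-4-(4,5-dimethoxynaphthalen-1-yl)-2-methylchroman
Product: 14 cladonaphchrom A, (2R,4S)-4-(4,5-dimethoxynaphthalen-1-yl)-2-methylchroman-5-ol
Conditions: H2 (1 atm), 10% Pd/C, EtOAc–MeOH, rt
Reagents that add atoms: none
Why: Catalytic hydrogenolysis of a benzyl aryl ether, in which only the O–CH2Ph bond is cleaved because the chroman C2–O bond is not benzylic and C4 carries no heteroatom, so both stereocentres and the naphthalene remain untouched at atmospheric pressure.

**Compound list**
1 | 2',6'-dihydroxyacetophenone | CC(=O)c1c(O)cccc1O | starting material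
2 | 1-[2-(benzyloxy)-6-hydroxyphenyl]ethan-1-one | CC(=O)c1c(O)cccc1OCc1ccccc1 | intermediate
3 | ethyl acetate | CCOC(C)=O | starting material
4 | 1-[2-(benzyloxy)-6-hydroxyphenyl]butane-1,3-dione | CC(=O)CC(=O)c1c(O)cccc1OCc1ccccc1 | intermediate
5 | 5-(benzyloxy)-2-methyl-4H-chromen-4-one | CC1=CC(=O)c2c(OCc3ccccc3)cccc2O1 | intermediate
6 | (R)-5-(benzyloxy)-2-methylchroman-4-one | C[C@@H]1CC(=O)c2c(OCc3ccccc3)cccc2O1 | intermediate
7 | (2R,4S)-5-(benzyloxy)-2-methylchroman-4-ol (cis) | C[C@@H]1C[C@H](O)c2c(OCc3ccccc3)cccc2O1 | intermediate
8 | 2-methoxyfuran | COc1ccco1 | starting material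
9 | (2R,4R)-5-(benzyloxy)-4-(5-methoxyfuran-2-yl)-2-methylchroman (trans) | C[C@@H]1C[C@@H](c2ccc(OC)o2)c2c(OCc3ccccc3)cccc2O1 | intermediate
10 | 3-methoxy-2-(trimethylsilyl)phenyl trifluoromethanesulfonate | COc1cccc(OS(=O)(=O)C(F)(F)F)c1[Si](C)(C)C | starting material
11 | 3-methoxybenzyne (1-methoxy-2,3-didehydrobenzene) | COC1=CC=CC#C1 | intermediate
12 | (1R,4R)-1-[(2R,4R)-5-(benzyloxy)-2-methylchroman-4-yl]-4,5-dimethoxy-1,4-dihydro-1,4-epoxynaphthalene (isomer drawn; the 1S,4S bridgehead isomer accompanies it) | C[C@@H]1C[C@@H]([C@@]23C=C[C@@](OC)(O2)c2c(OC)cccc23)c2c(OCc3ccccc3)cccc2O1 | intermediate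
13 | (2R,4S)-5-(benzyloxy)-4-(4,5-dimethoxynaphthalen-1-yl)-2-methylchroman | COc1cccc2c([C@@H]3C[C@@H](C)Oc4cccc(OCc5ccccc5)c43)ccc(OC)c12 | intermediate
14 | cladonaphchrom A, (2R,4S)-4-(4,5-dimethoxynaphthalen-1-yl)-2-methylchroman-5-ol | COc1cccc2c([C@@H]3C[C@@H](C)Oc4cccc(O)c43)ccc(OC)c12 | target

Total step count: 8. Longest linear sequence: 8 steps (1 → 14).

**Steps most likely to fail**

Step 7. The bridged ketal may ionise faster than it is reduced. Loss of the methyl group from the oxocarbenium ion, or a dienone–phenol-type 1,2-shift of the chromanyl group, could then compete with deoxygenation, and residual Lewis acid may attack the benzyl ether.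
- The fallback sets out from 12 and separates ring opening from reduction.
- Brief treatment with dilute aqueous HCl in THF hydrolyses the ketal on purpose to the p-quinol (4R)-4-[(2R,4R)-5-(benzyloxy)-2-methylchroman-4-yl]-4-hydroxy-8-methoxynaphthalen-1(4H)-one F1 (with its 4S epimer).
- Zn dust in AcOH then effects the known reductive aromatisation of p-quinols to 4-[(2R,4S)-5-(benzyloxy)-2-methylchroman-4-yl]-8-methoxynaphthalen-1-ol F2.
- O-methylation (MeI, K2CO3, DMF) returns to the route at 13.

Step 5. Acid-promoted hydrolysis or oligomerisation of the methoxyfuran may erode the coupling. So may collapse of the furan-derived oxocarbenium ion by demethylation instead of proton loss, or incomplete trans selectivity.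
- The fallback sets out from 7 and installs the methoxy group only after the C–C bond.
- Friedel–Crafts alkylation of acid-tolerant furan (large excess, p-TsOH·H2O cat., CH2Cl2) should give (2R,4R)-5-(benzyloxy)-4-(furan-2-yl)-2-methylchroman F3.
- α-Lithiation of the furan (n-BuLi, THF, −78 → 0 °C) and an I2 quench give (2R,4R)-5-(benzyloxy)-4-(5-iodofuran-2-yl)-2-methylchroman F4.
- Ullmann-type methoxylation (CuI, 1,10-phenanthroline, NaOMe, MeOH–toluene, heat) returns to the route at 9.

Step 6. Cycloaddition at the crowded furan α-carbon may be slow, so that the aryne is consumed by side reactions. Head-to-head selectivity may erode, and the ketal may open during isolation.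
- The fallback sets out from 7 and gives up the construction of the naphthalene.
- The chroman-4-ylium ion is intercepted directly by purchased 1,8-dimethoxynaphthalene (COc1cccc2cccc(OC)c12; p-TsOH·H2O cat., CH2Cl2, 0 °C → rt).
- This arene reacts at the position para to a methoxy group and, for the same conformational reasons as in step 5, trans to the methyl group.
- The sequence returns to the route at 13 and makes no compound outside the list (F0).

**Further compounds**
F1 | step 7 | (4R)-4-[(2R,4R)-5-(benzyloxy)-2-methylchroman-4-yl]-4-hydroxy-8-methoxynaphthalen-1(4H)-one | C[C@@H]1C[C@@H]([C@]2(O)C=CC(=O)c3c(OC)cccc32)c2c(OCc3ccccc3)cccc2O1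
F2 | step 7 | 4-[(2R,4S)-5-(benzyloxy)-2-methylchroman-4-yl]-8-methoxynaphthalen-1-ol | COc1cccc2c([C@@H]3C[C@@H](C)Oc4cccc(OCc5ccccc5)c43)ccc(O)c12
F3 | step 5 | (2R,4R)-5-(benzyloxy)-4-(furan-2-yl)-2-methylchroman | C[C@@H]1C[C@@H](c2ccco2)c2c(OCc3ccccc3)cccc2O1
F4 | step 5 | (2R,4R)-5-(benzyloxy)-4-(5-iodofuran-2-yl)-2-methylchroman | C[C@@H]1C[C@@H](c2ccc(I)o2)c2c(OCc3ccccc3)cccc2O1
F0 | step 6 | none | none
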